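**Retrosynthetic overview**
1. The 1,2-dioxane ring is closed last. The C3–O bond comes from intramolecular oxa-Michael addition of a C6 tertiary hydroperoxide to a butenolide, and the tether at C4 enforces the cis ring fusion.
2. The C6–OO bond comes from cobalt-catalysed Markovnikov silylperoxidation of a 1,1-disubstituted alkene, which is made by methylenation of a C6 ketone.
3. The butenolide ring is closed first. A Z-selective Horner–Wadsworth–Emmons olefination of a C3 aldehyde adds C1–C2, and the C4 oxygen then lactonises.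
4. The key C4–C5 bond comes from a catalytic enantioselective Mukaiyama aldol addition of the terminal silyl enol ether of 12-phenyldodecan-2-one to methyl pyruvate. This step sets C4.
5. 12-Phenyldodecan-2-one comes from methyl undec-10-enoate and bromobenzene by hydroboration/Suzuki coupling, followed by a Weinreb ketone synthesis.

Numbering used: C1 lactone C=O, C2 CH2, C3 CH(OO), C4 C(CH3)(O-lactone), C5 ring CH2, C6 C(CH3)(OO)(10-phenyldecyl). The target is (3R,4R,6R) and cis-fused.
Assumption: no known peroxidation sets an acyclic tertiary C–OO centre such as C6 with useful selectivity, so C6 is made as a roughly 1:1 mixture and the (6R) epimer is secured by chromatography of the final bicycles (at most 50 % in that step).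

**Step 1**
Reactants: 1 methyl undec-10-enoate; 2 bromobenzene
Product: 4 methyl 11-phenylundecanoate, via B-alkyl-9-BBN borane 3 (not isolated)
Conditions: 9-BBN-H, THF, 0 °C to rt; then 2, PdCl2(dppf) (3 mol %), K2CO3, DMF/H2O, 50 °C
Reagents that add atoms: 9-BBN-H (9-borabicyclo[3.3.1]nonane), B1C2CCCC1CCC2 (its boryl group is held only in 3; 4 keeps one H from it)
Why: Anti-Markovnikov hydroboration touches only the terminal alkene, and the B-alkyl Suzuki–Miyaura coupling with an aryl bromide under carbonate base leaves the methyl ester intact, with no stereocenter formed.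

**Step 2**
Reactants: 4 methyl 11-phenylundecanoate
Product: 5 N-methoxy-N-methyl-11-phenylundecanamide
Conditions: MeNH(OMe)·HCl, iPrMgCl, THF, −20 to 0 °C
Reagents that add atoms: N,O-dimethylhydroxylamine hydrochloride, CNOC.Cl
Why: Weinreb amide formation by aminolysis of an unhindered methyl ester with the magnesium amide made in the flask is a standard, high-yielding acyl substitution.

**Step 3**
Reactants: 5 N-methoxy-N-methyl-11-phenylundecanamide
Product: 7 12-phenyldodecan-2-one, via magnesium hemiaminal chelate 6 (not isolated)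
Conditions: MeMgBr, THF, 0 °C; 1 M HCl
Reagents that add atoms: methylmagnesium bromide, C[Mg]Br
Why: In this Weinreb ketone synthesis the chelate 6 survives until the acidic quench, so exactly one methyl group (the future C5) is delivered.

**Step 4**
Reactants: 7 12-phenyldodecan-2-one
Product: 9 trimethyl[(12-phenyldodec-1-en-2-yl)oxy]silane, via lithium enolate 8 (not isolated)
Conditions: LiN(iPr)2, Me3SiCl (internal trap), THF, −78 °C; pentane/cold aq. NaHCO3 work-up, used crude
Reagents that add atoms: chlorotrimethylsilane, C[Si](C)(C)Cl; lithium diisopropylamide, [Li]N(C(C)C)C(C)C (lithium is held only in 8)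
Why: Kinetic enolisation of a methyl alkyl ketone by the hindered amide at −78 °C with in-situ silylation removes a CH3 proton (typically at least 9:1) to give the terminal silyl enol ether, and the minor internal isomer is removed after step 5.

**Step 5 (key fragment union)**
Reactants: 9 trimethyl[(12-phenyldodec-1-en-2-yl)oxy]silane; 10 methyl pyruvate
Product: 12 methyl (R)-2-hydroxy-2-methyl-4-oxo-14-phenyltetradecanoate, via O-trimethylsilyl aldol adduct 11 (not isolated)
Conditions: Cu(OTf)2 (10 mol %), (R,R)-tBu-box [2,2'-(propane-2,2-diyl)bis((4R)-4-tert-butyl-4,5-dihydrooxazole)] (11 mol %), THF, −78 °C; then 1 M HCl, THF, rt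
Reagents that add atoms: none
Why: In this catalytic enantioselective Mukaiyama aldol addition the pyruvate chelates the square-planar divalent copper bis(oxazoline) complex through both carbonyl oxygens and the tert-butyl groups block one ketone face, and because the (S,S) ligand gives (S)-tertiary carbinols by si-face attack (typically above 90 % ee with silyl enol ethers and ketene acetals), the (R,R) ligand sets C4 as (R) while forming the C4–C5 bond between the chain fragment and the pyruvate fragment.

**Step 6**
Reactants: 12 methyl (R)-2-hydroxy-2-methyl-4-oxo-14-phenyltetradecanoate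
Product: 13 methyl (R)-2-methyl-4-oxo-14-phenyl-2-(triethylsilyloxy)tetradecanoate
Conditions: Et3SiOTf, 2,6-lutidine, CH2Cl2, −78 to 0 °C
Reagents that add atoms: triethylsilyl triflate, CC[Si](CC)(CC)OS(=O)(=O)C(F)(F)F
Why: O-silylation with the silyl triflate is fast enough for a tertiary alcohol at low temperature without enol-silylating the ketone, and it shuts off retro-aldol cleavage in the steps that follow.

**Step 7**
Reactants: 13 methyl (R)-2-methyl-4-oxo-14-phenyl-2-(triethylsilyloxy)tetradecanoate
Product: 14 methyl (R)-2-methyl-4-methylidene-14-phenyl-2-(triethylsilyloxy)tetradecanoate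
Conditions: Zn, CH2Br2, TiCl4, THF, −40 to 5 °C (aged); then 13, CH2Cl2, rt
Reagents that add atoms: dibromomethane, BrCBr
Why: In the Takai–Lombardo methylenation the non-basic zinc/titanium methylene reagent olefinates ketones but not esters, which avoids the enolisation and β-elimination of silanolate that a basic ylide could trigger in this β-silyloxy ketone, and C4 is untouched.

**Step 8**
Reactants: 14 methyl (R)-2-methyl-4-methylidene-14-phenyl-2-(triethylsilyloxy)tetradecanoate
Product: 15 (R)-2-methyl-4-methylidene-14-phenyl-2-(triethylsilyloxy)tetradecan-1-ol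
Conditions: iBu2AlH (2.5 equiv), CH2Cl2, −78 to 0 °C; aq. KNaC4H4O6 (tartrate)
Reagents that add atoms: none
Why: Full hydride reduction of the ester to the primary alcohol avoids mixtures from partial reduction, the isolated alkene and the tertiary silyl ether are inert, and the poorly nucleophilic aluminium alkoxide does not provoke silyl migration.

**Step 9**
Reactants: 15 (R)-2-methyl-4-methylidene-14-phenyl-2-(triethylsilyloxy)tetradecan-1-ol
Product: 16 (R)-2-methyl-4-methylidene-14-phenyl-2-(triethylsilyloxy)tetradecanal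
Conditions: Dess–Martin periodinane, NaHCO3, CH2Cl2, 0 °C to rt
Reagents that add atoms: none
Why: The buffered Dess–Martin oxidation stops at the aldehyde and spares the alkene and silyl ether, and the α-carbon is quaternary so it cannot epimerise.

**Step 10**
Reactants: 16 (R)-2-methyl-4-methylidene-14-phenyl-2-(triethylsilyloxy)tetradecanal
Product: 17 methyl (2Z,4R)-4-methyl-6-methylidene-16-phenyl-4-(triethylsilyloxy)hexadec-2-enoate
Conditions: (CF3CH2O)2P(O)CH2CO2Me, KN(SiMe3)2, 18-crown-6, THF, −78 °C
Reagents that add atoms: methyl bis(2,2,2-trifluoroethyl)phosphonoacetate, COC(=O)CP(=O)(OCC(F)(F)F)OCC(F)(F)F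
Why: In the Still–Gennari variant of the Horner–Wadsworth–Emmons olefination the electron-poor phosphonate with a dissociated potassium ion collapses rapidly from the kinetic adduct to the Z-enoate needed for ring closure, and any E isomer is removed by chromatography.

**Step 11 (first ring)**
Reactants: 17 methyl (2Z,4R)-4-methyl-6-methylidene-16-phenyl-4-(triethylsilyloxy)hexadec-2-enoate
Product: 19 (R)-5-methyl-5-(2-methylidene-12-phenyldodecyl)furan-2(5H)-one, via Z-hydroxy enoate 18 (not isolated)
Conditions: HF·pyridine, pyridine, THF, 0 °C to rt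
Reagents that add atoms: none
Why: Pyridine-buffered fluoride desilylation spares the acid-sensitive 1,1-disubstituted alkene and frees the tertiary alcohol of 18, which sits cis to the ester on a gem-disubstituted carbon and lactonises spontaneously (intramolecular transesterification) without breaking the C4–O bond, so (R) is retained.

**Step 12**
Reactants: 19 (R)-5-methyl-5-(2-methylidene-12-phenyldodecyl)furan-2(5H)-one
Product: 20 (5R)-5-methyl-5-[2-methyl-12-phenyl-2-(triethylsilylperoxy)dodecyl]furan-2(5H)-one (about 1:1 epimers at C6)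
Conditions: Co(thd)2 (thd = 2,2,6,6-tetramethylheptane-3,5-dionate, 10 mol %), O2 (1 atm), Et3SiH, ClCH2CH2Cl, rt
Reagents that add atoms: dioxygen, O=O; triethylsilane, CC[SiH](CC)CC
Why: In the Mukaiyama–Isayama hydroperoxysilylation with the divalent cobalt catalyst, hydrogen-atom transfer goes to the electron-rich 1,1-disubstituted alkene far faster than to the electron-poor butenolide and gives the tertiary C6 radical (Markovnikov), which traps O2 and is silylated, but this planar acyclic radical is remote from C4, so C6 forms without control and the epimers are parted after step 13.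

**Step 13 (second ring)**
Reactants: 20 (5R)-5-methyl-5-[2-methyl-12-phenyl-2-(triethylsilylperoxy)dodecyl]furan-2(5H)-one
Product: 22 (3R,4aR,7aR)-3,4a-dimethyl-3-(10-phenyldecyl)tetrahydrofuro[3,2-c][1,2]dioxin-6(3H)-one (the target), via hydroperoxy butenolide 21 (not isolated)
Conditions: HCl (cat.), MeOH, 0 °C; evaporate; Et2NH (0.2 equiv), CF3CH2OH, rt; SiO2 chromatography
Reagents that add atoms: none
Why: Acid methanolysis unmasks hydroperoxide 21 and an amine-catalysed 6-exo-trig intramolecular oxa-Michael addition closes the 1,2-dioxane, and because the tether hangs from C4 the peroxide reaches C3 only from the face carrying C5, which gives exclusively the cis-fused (3R) junction, while the rigid (6R) and (6S) bicycles (axial versus equatorial C6 methyl) are separable on silica gel and are assigned by NOESY and 13C data.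

**Compound list**
1 | methyl undec-10-enoate | COC(=O)CCCCCCCCC=C | starting material
2 | bromobenzene | Brc1ccccc1 | starting material
3 | methyl 11-(9-borabicyclo[3.3.1]nonan-9-yl)undecanoate | COC(=O)CCCCCCCCCCB1C2CCCC1CCC2 | intermediate
4 | methyl 11-phenylundecanoate | COC(=O)CCCCCCCCCCc1ccccc1 | intermediate
5 | N-methoxy-N-methyl-11-phenylundecanamide | CON(C)C(=O)CCCCCCCCCCc1ccccc1 | intermediate
6 | bromomagnesium 2-[methoxy(methyl)amino]-12-phenyldodecan-2-olate | CON(C)C(C)(O[Mg]Br)CCCCCCCCCCc1ccccc1 | intermediate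
7 | 12-phenyldodecan-2-one | CC(=O)CCCCCCCCCCc1ccccc1 | intermediate
8 | lithium 12-phenyldodec-1-en-2-olate | [Li]OC(=C)CCCCCCCCCCc1ccccc1 | intermediate
9 | trimethyl[(12-phenyldodec-1-en-2-yl)oxy]silane | C=C(O[Si](C)(C)C)CCCCCCCCCCc1ccccc1 | intermediate
10 | methyl pyruvate | CC(=O)C(=O)OC | starting material
11 | methyl (R)-2-methyl-4-oxo-14-phenyl-2-(trimethylsilyloxy)tetradecanoate | COC(=O)[C@](C)(O[Si](C)(C)C)CC(=O)CCCCCCCCCCc1ccccc1 | intermediate
12 | methyl (R)-2-hydroxy-2-methyl-4-oxo-14-phenyltetradecanoate | COC(=O)[C@](C)(O)CC(=O)CCCCCCCCCCc1ccccc1 | intermediate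
13 | methyl (R)-2-methyl-4-oxo-14-phenyl-2-(triethylsilyloxy)tetradecanoate | COC(=O)[C@](C)(O[Si](CC)(CC)CC)CC(=O)CCCCCCCCCCc1ccccc1 | intermediate
14 | methyl (R)-2-methyl-4-methylidene-14-phenyl-2-(triethylsilyloxy)tetradecanoate | COC(=O)[C@](C)(O[Si](CC)(CC)CC)CC(=C)CCCCCCCCCCc1ccccc1 | intermediate
15 | (R)-2-methyl-4-methylidene-14-phenyl-2-(triethylsilyloxy)tetradecan-1-ol | OC[C@](C)(O[Si](CC)(CC)CC)CC(=C)CCCCCCCCCCc1ccccc1 | intermediate
16 | (R)-2-methyl-4-methylidene-14-phenyl-2-(triethylsilyloxy)tetradecanal | O=C[C@](C)(O[Si](CC)(CC)CC)CC(=C)CCCCCCCCCCc1ccccc1 | intermediate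
17 | methyl (2Z,4R)-4-methyl-6-methylidene-16-phenyl-4-(triethylsilyloxy)hexadec-2-enoate | COC(=O)/C=C\[C@](C)(O[Si](CC)(CC)CC)CC(=C)CCCCCCCCCCc1ccccc1 | intermediate
18 | methyl (2Z,4R)-4-hydroxy-4-methyl-6-methylidene-16-phenylhexadec-2-enoate | COC(=O)/C=C\[C@](C)(O)CC(=C)CCCCCCCCCCc1ccccc1 | intermediate
19 | (R)-5-methyl-5-(2-methylidene-12-phenyldodecyl)furan-2(5H)-one | O=C1C=C[C@](C)(O1)CC(=C)CCCCCCCCCCc2ccccc2 | intermediate
20 | (5R)-5-methyl-5-[2-methyl-12-phenyl-2-(triethylsilylperoxy)dodecyl]furan-2(5H)-one, about 1:1 epimers at C6 | O=C1C=C[C@](C)(O1)CC(C)(OO[Si](CC)(CC)CC)CCCCCCCCCCc2ccccc2 | intermediate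
21 | (5R)-5-(2-hydroperoxy-2-methyl-12-phenyldodecyl)-5-methylfuran-2(5H)-one, about 1:1 epimers at C6 | O=C1C=C[C@](C)(O1)CC(C)(OO)CCCCCCCCCCc2ccccc2 | intermediate
22 | (3R,4aR,7aR)-3,4a-dimethyl-3-(10-phenyldecyl)tetrahydrofuro[3,2-c][1,2]dioxin-6(3H)-one | C[C@@]1(CCCCCCCCCCc2ccccc2)C[C@@]2(C)OC(=O)C[C@H]2OO1 | target

**Totals**
Total step count: 13. Longest linear sequence: 13 steps (1 to 22).

**Three steps most likely to fail**

*Step 5.* The donor is an ordinary ketone silyl enol ether that carries a few percent of its internal isomer, so rate and ee may fall short of the benchmark cases. The fallback sets out from methyl pyruvate 10 (with bromobenzene 2 for the chain) and comes back at 13. It sets C4 with the best-behaved donor class and attaches the chain afterwards by acyl cross-coupling. S-Ethyl thioacetate with LiN(iPr)2/Me3SiCl gives 1-(ethylsulfanyl)-1-(trimethylsilyloxy)ethene F1. This compound and 10, under the same Cu(OTf)2/(R,R)-tBu-box catalyst, give methyl (R)-4-(ethylsulfanyl)-2-methyl-4-oxo-2-(trimethylsilyloxy)butanoate F2. Hydrolysis with 1 M HCl gives methyl (R)-4-(ethylsulfanyl)-2-hydroxy-2-methyl-4-oxobutanoate F3, and Et3SiOTf/2,6-lutidine then gives methyl (R)-4-(ethylsulfanyl)-2-methyl-4-oxo-2-(triethylsilyloxy)butanoate F4. Separately, 10-bromodec-1-ene and 9-BBN-H give 9-(10-bromodecyl)-9-borabicyclo[3.3.1]nonane F5, which is coupled with 2 as in step 1 to give (10-bromodecyl)benzene F6. Zn dust with catalytic I2 in DMA at 80 °C converts this into bromo(10-phenyldecyl)zinc F7. A Fukuyama ketone synthesis of the thioester with the zinc reagent (PdCl2(PPh3)2, toluene, rt) gives 13.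

*Step 7.* The Lewis-acidic zinc/titanium slurry may strip the silyl ether or stall on this neopentyl-type ketone. The fallback sets out from 13 and comes back at 14. It is a two-stage Peterson olefination with a non-basic organocerium reagent. Me3SiCH2MgCl/CeCl3 in THF at −78 °C adds to the ketone only. Quenching cold, so that the new alkoxide cannot lactonise onto the ester, gives methyl (2R)-4-hydroxy-2-methyl-14-phenyl-2-(triethylsilyloxy)-4-[(trimethylsilyl)methyl]tetradecanoate F8, and both carbinol epimers serve equally. Brief exposure to catalytic BF3·OEt2 in CH2Cl2 at −78 °C (or silica gel) eliminates Me3SiOH through the β-silyl-stabilised tertiary cation and gives 14.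

*Step 12.* The butenolide may be partly reduced or oxygenated under the cobalt/silane/O2 conditions, and the step has no stereocontrol at C6. The fallback sets out from alcohol 15 and comes back at hydroperoxide 21. It installs the peroxide before any electron-poor alkene exists and never exposes it to a hydride reagent. The same Co(thd)2/O2/Et3SiH reaction on 15 gives (2R)-2,4-dimethyl-14-phenyl-2-(triethylsilyloxy)-4-(triethylsilylperoxy)tetradecan-1-ol F9. Dess–Martin oxidation gives (2R)-2,4-dimethyl-14-phenyl-2-(triethylsilyloxy)-4-(triethylsilylperoxy)tetradecanal F10. Still–Gennari olefination at −78 °C gives methyl (2Z,4R)-4,6-dimethyl-16-phenyl-4-(triethylsilyloxy)-6-(triethylsilylperoxy)hexadec-2-enoate F11. HF·pyridine strips both silyl groups to give methyl (2Z,4R)-6-hydroperoxy-4-hydroxy-4,6-dimethyl-16-phenylhexadec-2-enoate F12. Under these non-basic conditions F12 lactonises before any conjugate addition and gives 21, which is then closed and separated as in step 13.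

**Further compounds**
F1 | step 5 | 1-(ethylsulfanyl)-1-(trimethylsilyloxy)ethene | C=C(SCC)O[Si](C)(C)C
F2 | step 5 | methyl (R)-4-(ethylsulfanyl)-2-methyl-4-oxo-2-(trimethylsilyloxy)butanoate | COC(=O)[C@](C)(O[Si](C)(C)C)CC(=O)SCC
F3 | step 5 | methyl (R)-4-(ethylsulfanyl)-2-hydroxy-2-methyl-4-oxobutanoate | COC(=O)[C@](C)(O)CC(=O)SCC
F4 | step 5 | methyl (R)-4-(ethylsulfanyl)-2-methyl-4-oxo-2-(triethylsilyloxy)butanoate | COC(=O)[C@](C)(O[Si](CC)(CC)CC)CC(=O)SCC
F5 | step 5 | 9-(10-bromodecyl)-9-borabicyclo[3.3.1]nonane | BrCCCCCCCCCCB1C2CCCC1CCC2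
F6 | step 5 | (10-bromodecyl)benzene | BrCCCCCCCCCCc1ccccc1
F7 | step 5 | bromo(10-phenyldecyl)zinc | Br[Zn]CCCCCCCCCCc1ccccc1
F8 | step 7 | methyl (2R)-4-hydroxy-2-methyl-14-phenyl-2-(triethylsilyloxy)-4-[(trimethylsilyl)methyl]tetradecanoate | COC(=O)[C@](C)(O[Si](CC)(CC)CC)CC(O)(C[Si](C)(C)C)CCCCCCCCCCc1ccccc1
F9 | step 12 | (2R)-2,4-dimethyl-14-phenyl-2-(triethylsilyloxy)-4-(triethylsilylperoxy)tetradecan-1-ol | OC[C@](C)(O[Si](CC)(CC)CC)CC(C)(OO[Si](CC)(CC)CC)CCCCCCCCCCc1ccccc1
F10 | step 12 | (2R)-2,4-dimethyl-14-phenyl-2-(triethylsilyloxy)-4-(triethylsilylperoxy)tetradecanal | O=C[C@](C)(O[Si](CC)(CC)CC)CC(C)(OO[Si](CC)(CC)CC)CCCCCCCCCCc1ccccc1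
F11 | step 12 | methyl (2Z,4R)-4,6-dimethyl-16-phenyl-4-(triethylsilyloxy)-6-(triethylsilylperoxy)hexadec-2-enoate | COC(=O)/C=C\[C@](C)(O[Si](CC)(CC)CC)CC(C)(OO[Si](CC)(CC)CC)CCCCCCCCCCc1ccccc1
F12 | step 12 | methyl (2Z,4R)-6-hydroperoxy-4-hydroxy-4,6-dimethyl-16-phenylhexadec-2-enoate | COC(=O)/C=C\[C@](C)(O)CC(C)(OO)CCCCCCCCCCc1ccccc1
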